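The 2-pyranone ring is opened in retrosynthesis at its enol-lactone bond O1–C6, which lies next to the methyl-bearing C5. C5 and C6 then become the two carbons of an alkyne, and C2–C4 a dimethoxy acrylate. The forward key step treats the acyclic (Z)-2,3-dimethoxy-2-en-4-ynoate methyl ester, carrying a 10-chlorodecyl chain on the alkyne, with ICl. In one operation the ester oxygen closes the six-membered ring onto the distal alkyne carbon, iodine is placed on C5 as the handle for the later methyl group, and the ester methyl leaves. Sulfur is introduced only at the end, by displacing the terminal chloride.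

Key step: step 7

Assumption: the enol ether made in step 6 is taken to settle, under acid equilibration, on the isomer with the ester cis to the alkyne, as 3-alkoxyacrylates do; this geometry matters only for the ring closure.

Step 1
Reactants: 1 10-bromodecan-1-ol; 2 lithium acetylide ethylenediamine complex
Product: 5 dodec-11-yn-1-ol, via lithium 10-bromodecan-1-olate 3 (not isolated), via lithium dodec-11-yn-1-olate 4 (not isolated)
Conditions: LiC≡CH·H2NCH2CH2NH2 (3 equiv), DMSO, 0 °C → rt; then H2O
Reagents that add atoms: none
Why: SN2 alkylation of an acetylide by a primary bromide in DMSO, in which the first equivalent of 2 only deprotonates the hydroxyl group to give 3, the second displaces bromide to give 4, and the amine complex does not isomerise the terminal alkyne at room temperature.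

Step 2
Reactants: 5 dodec-11-yn-1-ol
Product: 7 12-chlorododec-1-yne, via alkoxytriphenylphosphonium chloride 6 (not isolated)
Conditions: PPh3, N-chlorosuccinimide, CH2Cl2, 0 °C → rt
Reagents that add atoms: N-chlorosuccinimide, O=C1CCC(=O)N1Cl
Why: Appel-type chlorination, in which the primary alcohol is activated as phosphonium salt 6 and displaced by chloride in an SN2 step under neutral conditions that leave the terminal alkyne untouched.

Step 3
Reactants: 7 12-chlorododec-1-yne
Product: 10 13-chlorotridec-2-ynal, via lithium 12-chlorododec-1-yn-1-ide 8 (not isolated), via lithium hemiaminolate 9 (not isolated)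
Conditions: n-BuLi (1.05 equiv), THF, −78 °C; DMF (2 equiv), −78 °C → rt; reverse quench into cold 10% aq. KH2PO4/MTBE
Reagents that add atoms: N,N-dimethylformamide, CN(C)C=O
Why: Formylation of a lithium acetylide with DMF, in which deprotonation of the alkyne far outruns any attack of n-BuLi on the primary chloride at −78 °C and the tetrahedral adduct 9 releases the ynal only in the buffered quench, so that liberated dimethylamine cannot add to the product.

Step 4
Reactants: 11 methyl methoxyacetate; 10 13-chlorotridec-2-ynal
Product: 14 methyl 15-chloro-3-hydroxy-2-methoxypentadec-4-ynoate (mixture of racemic diastereomers), via lithium 1,2-dimethoxyethen-1-olate 12 (not isolated), via lithium aldolate 13 (not isolated)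
Conditions: LiN(i-Pr)2 (commercial solution, 1.2 equiv), 11, THF, −78 °C; then 10, −78 °C; AcOH quench at −78 °C
Reagents that add atoms: none
Why: Directed aldol addition of the preformed ester enolate 12 to the unhindered ynal in the 1,2 sense, in which the two new stereocentres at C2 and C3 are formed without control, which is harmless because both are erased in steps 5 and 6.

Step 5
Reactants: 14 methyl 15-chloro-3-hydroxy-2-methoxypentadec-4-ynoate
Product: 15 methyl 15-chloro-2-methoxy-3-oxopentadec-4-ynoate
Conditions: Dess–Martin periodinane (1.2 equiv), CH2Cl2, 0 °C → rt; aq. Na2S2O3/NaHCO3 work-up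
Reagents that add atoms: none
Why: Dess–Martin oxidation of the secondary propargylic alcohol under nearly neutral conditions should give the β-keto ester without touching the alkyne or the alkyl chloride, and it removes the C3 stereocentre while leaving C2 freely epimerisable.

Step 6
Reactants: 15 methyl 15-chloro-2-methoxy-3-oxopentadec-4-ynoate
Product: 17 methyl (2Z)-15-chloro-2,3-dimethoxypentadec-2-en-4-ynoate, via dimethyl ketal 16 (not isolated)
Conditions: HC(OCH3)3 (5 equiv), H2SO4 (cat.), CH3OH, rt → 50 °C
Reagents that add atoms: trimethyl orthoformate, COC(OC)OC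
Why: Acid-catalysed ketalisation with the orthoformate and loss of methanol from ketal 16 toward the acidic C2–H (enol etherification) should give the conjugated enol ether, and because protonation at C2 is reversible the geometry is set thermodynamically, which is expected to put the C3 methoxy group anti to the ester and the slim alkyne cis to it.

Step 7
Reactants: 17 methyl (2Z)-15-chloro-2,3-dimethoxypentadec-2-en-4-ynoate
Product: 20 6-(10-chlorodecyl)-5-iodo-3,4-dimethoxy-2H-pyran-2-one, via iodirenium chloride 18 (not isolated), via 2-methoxypyrylium chloride 19 (not isolated)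
Conditions: ICl (1.2 equiv, added dropwise), CH2Cl2, −78 °C → 0 °C, dark; then aq. Na2S2O3
Reagents that add atoms: iodine monochloride, ClI
Why: ICl transfers I+ to the triple bond to give the bridged iodirenium ion 18, the carbonyl oxygen of the Z-held ester opens it anti at the distal, chain-bearing carbon to give the 2-methoxypyrylium chloride 19, and chloride then removes the O-methyl group by SN2 as CH3Cl to leave the neutral pyranone. The closest known reaction type is the electrophilic iodocyclisation (iodolactonisation) of (Z)-2-en-4-ynoate esters to 5-iodo-2-pyranones. The single new ring, the pyranone, closes in the 6-endo-dig mode by forming O1–C6. No stereocentre is created, so no stereocontrol is needed. The step needs 6-endo instead of 5-exo closure, secured because the alkyl-substituted carbon δ to the carbonyl group takes the larger share of positive charge in 18, whereas the proximal carbon sits next to the inductively withdrawing C(OCH3)= unit and could only be reached by bending the planar enyne. It also needs ICl to attack the alkyne and not the dimethoxy alkene, secured because that alkene is tetrasubstituted and deactivated by the ester, while its β-methoxy donor (C3 of 17, the later C4) makes the carbonyl oxygen a better nucleophile.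

Step 8
Reactants: 20 6-(10-chlorodecyl)-5-iodo-3,4-dimethoxy-2H-pyran-2-one
Product: 21 6-(10-chlorodecyl)-3,4-dimethoxy-5-methyl-2H-pyran-2-one
Conditions: Sn(CH3)4 (3 equiv), Pd(PPh3)4 (5 mol %), CuI (10 mol %), DMF, 80 °C, sealed tube
Reagents that add atoms: tetramethylstannane, C[Sn](C)(C)C
Why: Stille cross-coupling, in which the electron-poor C5–I bond adds readily to zerovalent palladium and methyl transfer from tin followed by reductive elimination installs the C5 methyl group under neutral conditions that spare the lactone and the unactivated primary chloride.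

Step 9
Reactants: 21 6-(10-chlorodecyl)-3,4-dimethoxy-5-methyl-2H-pyran-2-one; 22 sodium methanethiolate
Product: 23 3,4-dimethoxy-5-methyl-6-[10-(methylsulfanyl)decyl]-2H-pyran-2-one
Conditions: NaSCH3 (1.2 equiv), DMF, 0 °C → rt
Reagents that add atoms: none
Why: SN2 displacement of the primary chloride by the soft thiolate in a dipolar aprotic solvent, run with near-stoichiometric reagent at low temperature so that the pyranone is not attacked, and placed last because a thioether would not tolerate ICl and would slow the palladium step.

Compound list
1 | 10-bromodecan-1-ol | OCCCCCCCCCCBr | starting material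
2 | lithium acetylide ethylenediamine complex | [Li+].[C-]#C.NCCN | starting material
3 | lithium 10-bromodecan-1-olate | [Li+].[O-]CCCCCCCCCCBr | intermediate (not isolated)
4 | lithium dodec-11-yn-1-olate | [Li+].[O-]CCCCCCCCCCC#C | intermediate (not isolated)
5 | dodec-11-yn-1-ol | C#CCCCCCCCCCCO | intermediate
6 | (dodec-11-yn-1-yloxy)triphenylphosphonium chloride | C#CCCCCCCCCCCO[P+](c1ccccc1)(c1ccccc1)c1ccccc1.[Cl-] | intermediate (not isolated)
7 | 12-chlorododec-1-yne | C#CCCCCCCCCCCCl | intermediate
8 | lithium 12-chlorododec-1-yn-1-ide | [Li+].[C-]#CCCCCCCCCCCCl | intermediate (not isolated)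
9 | lithium 13-chloro-1-(dimethylamino)tridec-2-yn-1-olate (racemic hemiaminolate) | [Li+].[O-]C(N(C)C)C#CCCCCCCCCCCCl | intermediate (not isolated)
10 | 13-chlorotridec-2-ynal | O=CC#CCCCCCCCCCCCl | intermediate
11 | methyl methoxyacetate | COCC(=O)OC | starting material
12 | lithium 1,2-dimethoxyethen-1-olate (enolate geometry not defined) | [Li+].[O-]C(OC)=COC | intermediate (not isolated)
13 | lithium 15-chloro-1,2-dimethoxy-1-oxopentadec-4-yn-3-olate (aldolate, mixture of racemic diastereomers) | [Li+].[O-]C(C#CCCCCCCCCCCCl)C(OC)C(=O)OC | intermediate (not isolated)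
14 | methyl 15-chloro-3-hydroxy-2-methoxypentadec-4-ynoate (mixture of racemic diastereomers) | COC(=O)C(OC)C(O)C#CCCCCCCCCCCCl | intermediate
15 | methyl 15-chloro-2-methoxy-3-oxopentadec-4-ynoate (racemic) | COC(=O)C(OC)C(=O)C#CCCCCCCCCCCCl | intermediate
16 | methyl 15-chloro-2,3,3-trimethoxypentadec-4-ynoate (racemic dimethyl ketal) | COC(=O)C(OC)C(OC)(OC)C#CCCCCCCCCCCCl | intermediate (not isolated)
17 | methyl (2Z)-15-chloro-2,3-dimethoxypentadec-2-en-4-ynoate (ester cis to the alkyne) | COC(=O)/C(OC)=C(/OC)C#CCCCCCCCCCCCl | intermediate
18 | 2-(10-chlorodecyl)-3-[(1Z)-1,2,3-trimethoxy-3-oxoprop-1-en-1-yl]iodiren-1-ium chloride (bridged iodonium ion) | COC(=O)/C(OC)=C(/OC)C1=C(CCCCCCCCCCCl)[I+]1.[Cl-] | intermediate (not isolated)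
19 | 6-(10-chlorodecyl)-5-iodo-2,3,4-trimethoxypyrylium chloride | COc1[o+]c(CCCCCCCCCCCl)c(I)c(OC)c1OC.[Cl-] | intermediate (not isolated)
20 | 6-(10-chlorodecyl)-5-iodo-3,4-dimethoxy-2H-pyran-2-one | COc1c(I)c(CCCCCCCCCCCl)oc(=O)c1OC | intermediate
21 | 6-(10-chlorodecyl)-3,4-dimethoxy-5-methyl-2H-pyran-2-one | COc1c(C)c(CCCCCCCCCCCl)oc(=O)c1OC | intermediate
22 | sodium methanethiolate | C[S-].[Na+] | starting material
23 | 3,4-dimethoxy-5-methyl-6-[10-(methylsulfanyl)decyl]-2H-pyran-2-one (no stereocentres) | COc1c(C)c(CCCCCCCCCCSC)oc(=O)c1OC | target

Total step count: 9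
Longest linear sequence: 9 steps, from 1 to 23

Steps most likely to fail

1. Step 7. The ring closure may lose regiocontrol, with oxygen attacking the proximal alkyne carbon in a 5-exo mode, or ICl may add to the electron-rich dimethoxy alkene before the alkyne is engaged. Fallback: setting out from 17, the ester is saponified (LiOH, THF/H2O, rt, then mild acidification) to (2Z)-15-chloro-2,3-dimethoxypentadec-2-en-4-ynoic acid F1. F1 is cycloisomerised without any halogen electrophile by a Lewis acid (ZnBr2 cat., THF, rt; a known 6-endo-selective lactonisation of (Z)-2-en-4-ynoic acids) to 6-(10-chlorodecyl)-3,4-dimethoxy-2H-pyran-2-one F2. Electrophilic iodination of F2 at C5, the only free ring position and one activated by the ring enol ether (N-iodosuccinimide, CF3CO2H cat., CH3CN, dark), comes back to the route at 20.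

2. Step 6. Under acid, methanol may add in conjugate fashion to the ynone, or the keto ester may cyclise onto the alkyne, and the equilibration may not settle cleanly on the Z geometry. Fallback: setting out from 15, O-methylation under basic, methanol-free conditions ((CH3)2SO4, Cs2CO3, DMF, 0 °C) is expected to give 17 together with its geometric isomer methyl (2E)-15-chloro-2,3-dimethoxypentadec-2-en-4-ynoate F3. F3 is separated and equilibrated with catalytic camphorsulfonic acid in dry CH2Cl2, where reversible protonation at C2 allows rotation about C2–C3, and is recycled, so that the material comes back to the route at 17.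

3. Step 9. The thiolate may attack the pyranone, by SN2 demethylation of the C4 methoxy group or by addition to the ring, in competition with the slower displacement of chloride. Fallback: setting out from 21, the less basic KSC(O)CH3 (DMF, NaI cat., 50 °C) should give S-[10-(3,4-dimethoxy-5-methyl-2-oxo-2H-pyran-6-yl)decyl] ethanethioate F4. Brief methanolysis in the presence of CH3I (K2CO3, CH3OH, 0 °C, degassed) releases potassium 10-(3,4-dimethoxy-5-methyl-2-oxo-2H-pyran-6-yl)decane-1-thiolate F5, which is methylated at once and so arrives at the target 23.

Further compounds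
F1 | step 7 | (2Z)-15-chloro-2,3-dimethoxypentadec-2-en-4-ynoic acid | OC(=O)/C(OC)=C(/OC)C#CCCCCCCCCCCCl
F2 | step 7 | 6-(10-chlorodecyl)-3,4-dimethoxy-2H-pyran-2-one | COc1cc(CCCCCCCCCCCl)oc(=O)c1OC
F3 | step 6 | methyl (2E)-15-chloro-2,3-dimethoxypentadec-2-en-4-ynoate | COC(=O)/C(OC)=C(\OC)C#CCCCCCCCCCCCl
F4 | step 9 | S-[10-(3,4-dimethoxy-5-methyl-2-oxo-2H-pyran-6-yl)decyl] ethanethioate | COc1c(C)c(CCCCCCCCCCSC(C)=O)oc(=O)c1OC
F5 | step 9 | potassium 10-(3,4-dimethoxy-5-methyl-2-oxo-2H-pyran-6-yl)decane-1-thiolate | COc1c(C)c(CCCCCCCCCC[S-])oc(=O)c1OC.[K+]
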